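A direct plan would C-prenylate the sodium phenoxide of methyl 4-hydroxybenzoate A1 to the ortho-prenylphenol A2, benzylate it to the benzyl ether A3, extend A3 by a crossed Claisen condensation to the alpha-benzyloxy beta-keto ester A4, fuse A4 with phloroglucinol A5 in a thermal Mentzer annulation to the 3,4'-di-O-benzyl flavonol A6, and hydrogenolyse both benzyl ethers of A6.
Its weakest steps would be:
- the ortho-C-prenylation of the phenoxide, where O-alkylation, double alkylation and allylic transposition compete and the outcome rests on ion pairing alone;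
- the melt annulation near 240 °C, which leaves the closure of ring C (chromone against coumarin, C- against O-acylation) to chance on the most advanced material and exposes the prenyl group to the melt;
- the final debenzylation, in which benzyl ether hydrogenolysis must outrun saturation of the prenyl olefin on the finished skeleton, after two steps spent only on putting the benzyl groups on.

Plan of the new route:
- Cuts: C2-C1' (ring B from ring C) and, in ring A, C4a-C5, C5-C6, C7-C8 and C8-C8a. Ring C is bought whole as kojic acid, ring B is attached second by Suzuki coupling, and ring A is built last.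
- Feature used: ring A is a resorcinol ring (C5-OH and C7-OH meta, H on C6 and C8) fused through C4a=C8a to a 4-pyranone with hydrogen at C4a. C4a=C8a-C8H=C5=O is therefore a vinylketene and C6-C7(O) an ynol ether, the two partners of a Danheiser benzannulation.
- Atom origins: the hydroxymethyl carbon of kojic acid becomes C5, diazomethane gives C8, and a silyl ynol ether gives C6 and C7-O.
- The prenyl group enters at a bromine-marked carbon by aryl-metal allylation, so no phenoxide C-alkylation occurs. Ring C is never closed, so there is no melt condensation. No benzyl ether and no H2 are used: the PMB ether falls to acid while O4' is still silylated, and the silyl ethers fall to buffered fluoride.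

Key step: step 12

Assumption: (triisopropylsilyloxy)ethyne, the ynol ether needed for the key step, is not taken as purchasable and is made in steps 9-11. The target has no stereocentre, so none has to be set.

**Step 1**
Reactants: 1 2-bromo-4-chlorophenol
Product: 2 (2-bromo-4-chlorophenoxy)triisopropylsilane
Conditions: TIPSCl (1.2 equiv), imidazole (2.5 equiv), DMF, 40 °C
Reagents that add atoms: chlorotriisopropylsilane, CC(C)[Si](Cl)(C(C)C)C(C)C
Why: Imidazole-promoted silyl ether formation; the bulky TIPS ether should carry O4' through the organometallic, basic, photochemical and acidic steps and keep this oxygen away from the prenyl olefin until the last step.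

**Step 2**
Reactants: 2 (2-bromo-4-chlorophenoxy)triisopropylsilane; 3 prenyl bromide (1-bromo-3-methylbut-2-ene)
Product: 5 [4-chloro-2-(3-methylbut-2-en-1-yl)phenoxy]triisopropylsilane, via arylmagnesium bromide 4 (not isolated)
Conditions: Mg turnings (1.5 equiv), LiCl (1.2 equiv), THF, rt; then 3 (1.3 equiv), Li2CuCl4 (3 mol%), THF, -10 °C → rt
Reagents that add atoms: magnesium, [Mg] (kept only in 4)
Why: Magnesium inserts into the C-Br bond only (C-Cl is inert at room temperature), and the copper-catalysed Kochi-type coupling of the aryl Grignard at the unhindered primary carbon of the allylic bromide should place the linear prenyl group at the carbon marked by bromine, with no O-alkylation and no ring regiochemistry to settle.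

**Step 3**
Reactants: 5 [4-chloro-2-(3-methylbut-2-en-1-yl)phenoxy]triisopropylsilane
Product: 6 triisopropyl[2-(3-methylbut-2-en-1-yl)-4-(4,4,5,5-tetramethyl-1,3,2-dioxaborolan-2-yl)phenoxy]silane
Conditions: B2pin2 (1.2 equiv), Pd2(dba)3 (1 mol%), XPhos (4 mol%), KOAc (3 equiv), 1,4-dioxane, 100 °C
Reagents that add atoms: bis(pinacolato)diboron, CC1(C)OB(OC1(C)C)B1OC(C)(C)C(C)(C)O1
Why: Miyaura borylation of the electron-rich aryl chloride with a bulky biarylphosphine; acetate is too weak a base to cleave the silyl ether or to start a Suzuki homocoupling.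

**Step 4**
Reactants: 7 kojic acid [5-hydroxy-2-(hydroxymethyl)-4H-pyran-4-one]
Product: 8 6-bromo-5-hydroxy-2-(hydroxymethyl)-4H-pyran-4-one
Conditions: NBS (1.05 equiv), DMF, 0 °C → rt, dark
Reagents that add atoms: N-bromosuccinimide, O=C1CCC(=O)N1Br
Why: Electrophilic bromination of the enolic 3-hydroxy-4-pyranone at C6, the carbon ortho to the free hydroxyl where kojic acid takes up electrophiles (as in its Mannich and aldol reactions); this marks the future C2 of the flavonol.

**Step 5**
Reactants: 8 6-bromo-5-hydroxy-2-(hydroxymethyl)-4H-pyran-4-one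
Product: 9 6-bromo-2-(hydroxymethyl)-5-[(4-methoxyphenyl)methoxy]-4H-pyran-4-one
Conditions: PMBCl (1.1 equiv), K2CO3 (1.5 equiv), DMF, rt
Reagents that add atoms: 4-methoxybenzyl chloride, COc1ccc(CCl)cc1
Why: Williamson etherification in which the weak base ionises only the enolic hydroxyl (pKa about 8) and not the primary alcohol; the PMB ether is chosen because mild acid removes it without hydrogen.

**Step 6**
Reactants: 9 6-bromo-2-(hydroxymethyl)-5-[(4-methoxyphenyl)methoxy]-4H-pyran-4-one
Product: 10 6-bromo-5-[(4-methoxyphenyl)methoxy]-4-oxo-4H-pyran-2-carboxylic acid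
Conditions: TEMPO (0.2 equiv), PhI(OAc)2 (2.2 equiv), MeCN/H2O 1:1, rt
Reagents that add atoms: water, O
Why: Oxoammonium-mediated oxidation of the primary alcohol through the aldehyde hydrate to the acid under near-neutral conditions that spare the PMB ether and the vinylogous acyl bromide; it is run before the prenyl group is on board, so no oxidant meets that olefin.

**Step 7**
Reactants: 10 6-bromo-5-[(4-methoxyphenyl)methoxy]-4-oxo-4H-pyran-2-carboxylic acid; 6 triisopropyl[2-(3-methylbut-2-en-1-yl)-4-(4,4,5,5-tetramethyl-1,3,2-dioxaborolan-2-yl)phenoxy]silane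
Product: 11 5-[(4-methoxyphenyl)methoxy]-6-[3-(3-methylbut-2-en-1-yl)-4-(triisopropylsilyloxy)phenyl]-4-oxo-4H-pyran-2-carboxylic acid
Conditions: 6 (1.2 equiv), Pd(dppf)Cl2 (5 mol%), K2CO3 (3.5 equiv), 1,4-dioxane/H2O 9:1, 70 °C; aq. citric acid work-up
Reagents that add atoms: none
Why: Suzuki-Miyaura coupling forms the C2-C1' bond; the C6-Br bond is a vinylogous acyl bromide that adds readily to zerovalent palladium, the carboxylate is tolerated, and the weak carbonate base should leave the aryl TIPS ether and the pyranone ring intact.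

**Step 8**
Reactants: 11 5-[(4-methoxyphenyl)methoxy]-6-[3-(3-methylbut-2-en-1-yl)-4-(triisopropylsilyloxy)phenyl]-4-oxo-4H-pyran-2-carboxylic acid
Product: 13 2-(diazoacetyl)-5-[(4-methoxyphenyl)methoxy]-6-[3-(3-methylbut-2-en-1-yl)-4-(triisopropylsilyloxy)phenyl]-4H-pyran-4-one, via mixed isobutyl carbonic anhydride 12 (not isolated)
Conditions: i-BuOCOCl (1.1 equiv), N-methylmorpholine (1.1 equiv), THF, -15 °C; then CH2N2 (3 equiv, Et2O), -15 → 5 °C
Reagents that add atoms: diazomethane, C=[N+]=[N-]; isobutyl chloroformate, CC(C)COC(Cl)=O (kept only in 12)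
Why: Acylation of diazomethane by the mixed carbonic anhydride (first stage of the Arndt-Eistert sequence); activation without HCl keeps the acid-labile PMB ether, and the acyl carbonyl of 12 is the more electrophilic site.

**Step 9**
Reactants: 14 tetrahydrofuran
Product: 16 triisopropyl(vinyloxy)silane, via lithium ethenolate 15 (not isolated)
Conditions: n-BuLi (1.0 equiv), THF (solvent), rt, 16 h; then TIPSCl (0.9 equiv), DMPU, 0 °C → rt
Reagents that add atoms: chlorotriisopropylsilane, CC(C)[Si](Cl)(C(C)C)C(C)C; n-butyllithium, [Li]CCCC (lithium kept only in 15)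
Why: 2-Lithiotetrahydrofuran undergoes the known [3+2] cycloreversion to ethene and the lithium enolate of acetaldehyde, which the hard chlorosilane silylates on oxygen.

**Step 10**
Reactants: 16 triisopropyl(vinyloxy)silane
Product: 18 [(Z)-2-bromoethenyloxy]triisopropylsilane, via dibromo ether 17 (not isolated)
Conditions: Br2 (1.0 equiv), CH2Cl2, -78 °C; then Et3N (1.5 equiv), -78 °C → rt
Reagents that add atoms: bromine, BrBr
Why: Bromine addition to the enol ether and amine-induced loss of HBr from the alpha-bromo ether is the classical route to 2-bromovinyl ethers; the hindered triisopropylsilyl group, which is known to let silyl enol ethers take up electrophiles at the beta carbon with the enol ether kept, should resist bromide-induced desilylation at -78 °C, and the Z isomer expected to predominate is set up for anti elimination in step 11.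

**Step 11**
Reactants: 18 [(Z)-2-bromoethenyloxy]triisopropylsilane
Product: 20 (ethynyloxy)triisopropylsilane [(triisopropylsilyloxy)ethyne], via lithium siloxyacetylide 19 (not isolated)
Conditions: LiN(i-Pr)2 (2.2 equiv), THF, -78 °C, 1 h; H2O quench at -78 °C; pentane extraction, distillation at reduced pressure
Reagents that add atoms: lithium diisopropylamide, [Li]N(C(C)C)C(C)C (lithium kept only in 19)
Why: Dehydrobromination of a 2-bromovinyl ether to the ynol ether, as in the classical synthesis of alkoxyacetylenes; the second equivalent of base holds the product as its acetylide until the cold quench, and the bulk of the silyl group should prevent its shift from oxygen to carbon.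

**Step 12**
Reactants: 13 2-(diazoacetyl)-5-[(4-methoxyphenyl)methoxy]-6-[3-(3-methylbut-2-en-1-yl)-4-(triisopropylsilyloxy)phenyl]-4H-pyran-4-one; 20 (ethynyloxy)triisopropylsilane
Product: 25 5-hydroxy-3-[(4-methoxyphenyl)methoxy]-2-[3-(3-methylbut-2-en-1-yl)-4-(triisopropylsilyloxy)phenyl]-7-(triisopropylsilyloxy)-4H-chromen-4-one, via pyranonylketene 21 (not isolated), via siloxycyclobutenone 22 (not isolated), via dienylketene 23 (not isolated), via cyclohexadienone tautomer 24 (not isolated)
Conditions: 20 (2.5 equiv), degassed ClCH2CH2Cl (0.05 M), hν (254 nm, low-pressure Hg lamps, Vycor), rt, until 13 is consumed; then 80 °C, 3 h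
Reagents that add atoms: none
Why: Irradiation expels N2 from 13 and the Wolff shift moves the pyranonyl group from the acyl carbon to the former diazo carbon, giving pyranonylketene 21 (C4a=C8a-C8H=C5=O in flavonol numbering); the electron-rich ynol ether 20 then adds in a [2+2] cycloaddition, its CH carbon bonding to the ketene carbonyl carbon (C5-C6) and its siloxy carbon to the ketene alpha-carbon (C7-C8), to give cyclobutenone 22. 4π-Electrocyclic opening of 22 (conrotatory at 80 °C, or induced by the light) cleaves the C5-C8 bond to dienylketene 23, whose double-bond isomers interconvert through 22 until the cis isomer closes ring A by a disrotatory six-electron electrocyclization between the ketene carbon C5 and C4a (the C3-H carbon of the pyranone), and the cyclohexadienone 24 enolises irreversibly to the chelated phenol 25. The closest known reaction type is the second-generation Danheiser benzannulation (photochemical aromatic annulation) of aryl, heteroaryl and alkenyl diazomethyl ketones with siloxyalkynes, which gives fused resorcinol monosilyl ethers such as oxygenated naphthalenes, benzofurans, benzothiophenes and indoles. Ring A is the only ring closed, by 6π-electrocyclization after the [2+2]/4π sequence has assembled its six carbons; the transient sp3 centres (C4 of 22, C4a of 24) vanish on aromatisation, so no stereocentre has to be controlled. The step needs regioselectivity in the [2+2], which the polarisation of the ynol ether against the ketene secures (silyloxy at C7, meta to the new C5 hydroxyl); a single site for the electrocyclization, which the substrate secures because the other neighbour of C8a is the ring oxygen; and chemoselectivity against the prenyl olefin, which is far less ketenophilic than the ynol ether.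

**Step 13**
Reactants: 25 5-hydroxy-3-[(4-methoxyphenyl)methoxy]-2-[3-(3-methylbut-2-en-1-yl)-4-(triisopropylsilyloxy)phenyl]-7-(triisopropylsilyloxy)-4H-chromen-4-one
Product: 26 3,5-dihydroxy-2-[3-(3-methylbut-2-en-1-yl)-4-(triisopropylsilyloxy)phenyl]-7-(triisopropylsilyloxy)-4H-chromen-4-one
Conditions: TFA (5 vol%), anisole (10 equiv), CH2Cl2, 0 °C, 30 min
Reagents that add atoms: none
Why: Acidolysis of the PMB ether with anisole as cation trap; the enolic O3 next to the C4 carbonyl is a good leaving group, the aryl TIPS ethers are stable to dilute cold TFA, and the phenol beside the prenyl group is still silylated, so acid-induced chroman closure has no nucleophile.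

**Step 14**
Reactants: 26 3,5-dihydroxy-2-[3-(3-methylbut-2-en-1-yl)-4-(triisopropylsilyloxy)phenyl]-7-(triisopropylsilyloxy)-4H-chromen-4-one
Product: 27 isolicoflavonol [3,5,7-trihydroxy-2-[4-hydroxy-3-(3-methylbut-2-en-1-yl)phenyl]-4H-chromen-4-one]
Conditions: TBAF (2.5 equiv), AcOH (3 equiv), degassed THF, 0 °C → rt
Reagents that add atoms: none
Why: Fluoride-induced cleavage of both aryl silyl ethers; acetic acid buffers the phenoxides, so the freed ortho-prenylphenol meets no strong acid and the air-sensitive flavonol anion is not left in base.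

**Compound list**
1 | 2-bromo-4-chlorophenol | Oc1ccc(Cl)cc1Br | starting material
2 | (2-bromo-4-chlorophenoxy)triisopropylsilane | CC(C)[Si](Oc1ccc(Cl)cc1Br)(C(C)C)C(C)C | intermediate
3 | prenyl bromide (1-bromo-3-methylbut-2-ene) | CC(C)=CCBr | starting material
4 | [5-chloro-2-(triisopropylsilyloxy)phenyl]magnesium bromide | CC(C)[Si](Oc1ccc(Cl)cc1[Mg]Br)(C(C)C)C(C)C | intermediate (not isolated)
5 | [4-chloro-2-(3-methylbut-2-en-1-yl)phenoxy]triisopropylsilane | CC(C)=CCc1cc(Cl)ccc1O[Si](C(C)C)(C(C)C)C(C)C | intermediate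
6 | triisopropyl[2-(3-methylbut-2-en-1-yl)-4-(4,4,5,5-tetramethyl-1,3,2-dioxaborolan-2-yl)phenoxy]silane | CC(C)=CCc1cc(B2OC(C)(C)C(C)(C)O2)ccc1O[Si](C(C)C)(C(C)C)C(C)C | intermediate
7 | kojic acid, 5-hydroxy-2-(hydroxymethyl)-4H-pyran-4-one | O=c1cc(CO)occ1O | starting material
8 | 6-bromo-5-hydroxy-2-(hydroxymethyl)-4H-pyran-4-one | O=c1cc(CO)oc(Br)c1O | intermediate
9 | 6-bromo-2-(hydroxymethyl)-5-[(4-methoxyphenyl)methoxy]-4H-pyran-4-one | O=c1cc(CO)oc(Br)c1OCc2ccc(OC)cc2 | intermediate
10 | 6-bromo-5-[(4-methoxyphenyl)methoxy]-4-oxo-4H-pyran-2-carboxylic acid | O=C(O)c1cc(=O)c(OCc2ccc(OC)cc2)c(Br)o1 | intermediate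
11 | 5-[(4-methoxyphenyl)methoxy]-6-[3-(3-methylbut-2-en-1-yl)-4-(triisopropylsilyloxy)phenyl]-4-oxo-4H-pyran-2-carboxylic acid | O=C(O)c1cc(=O)c(OCc2ccc(OC)cc2)c(-c2ccc(O[Si](C(C)C)(C(C)C)C(C)C)c(CC=C(C)C)c2)o1 | intermediate
12 | mixed anhydride of 11 with isobutyl carbonic acid | CC(C)COC(=O)OC(=O)c1cc(=O)c(OCc2ccc(OC)cc2)c(-c2ccc(O[Si](C(C)C)(C(C)C)C(C)C)c(CC=C(C)C)c2)o1 | intermediate (not isolated)
13 | 2-(diazoacetyl)-5-[(4-methoxyphenyl)methoxy]-6-[3-(3-methylbut-2-en-1-yl)-4-(triisopropylsilyloxy)phenyl]-4H-pyran-4-one | [N-]=[N+]=CC(=O)c1cc(=O)c(OCc2ccc(OC)cc2)c(-c2ccc(O[Si](C(C)C)(C(C)C)C(C)C)c(CC=C(C)C)c2)o1 | intermediate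
14 | tetrahydrofuran | C1CCOC1 | starting material
15 | lithium ethenolate (lithium enolate of acetaldehyde) | [Li]OC=C | intermediate (not isolated)
16 | triisopropyl(vinyloxy)silane | C=CO[Si](C(C)C)(C(C)C)C(C)C | intermediate
17 | (1,2-dibromoethoxy)triisopropylsilane (racemic) | BrCC(Br)O[Si](C(C)C)(C(C)C)C(C)C | intermediate (not isolated)
18 | [(Z)-2-bromoethenyloxy]triisopropylsilane | Br/C=C\O[Si](C(C)C)(C(C)C)C(C)C | intermediate
19 | lithium (triisopropylsilyloxy)acetylide | [Li]C#CO[Si](C(C)C)(C(C)C)C(C)C | intermediate (not isolated)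
20 | (ethynyloxy)triisopropylsilane | C#CO[Si](C(C)C)(C(C)C)C(C)C | intermediate
21 | 5-[(4-methoxyphenyl)methoxy]-6-[3-(3-methylbut-2-en-1-yl)-4-(triisopropylsilyloxy)phenyl]-2-(2-oxoethenyl)-4H-pyran-4-one (ketene) | O=C=Cc1cc(=O)c(OCc2ccc(OC)cc2)c(-c2ccc(O[Si](C(C)C)(C(C)C)C(C)C)c(CC=C(C)C)c2)o1 | intermediate (not isolated)
22 | 5-[(4-methoxyphenyl)methoxy]-6-[3-(3-methylbut-2-en-1-yl)-4-(triisopropylsilyloxy)phenyl]-2-[4-oxo-2-(triisopropylsilyloxy)cyclobut-2-en-1-yl]-4H-pyran-4-one (racemic) | O=C1C=C(O[Si](C(C)C)(C(C)C)C(C)C)C1c1cc(=O)c(OCc2ccc(OC)cc2)c(-c2ccc(O[Si](C(C)C)(C(C)C)C(C)C)c(CC=C(C)C)c2)o1 | intermediate (not isolated)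
23 | 5-[(4-methoxyphenyl)methoxy]-6-[3-(3-methylbut-2-en-1-yl)-4-(triisopropylsilyloxy)phenyl]-2-[4-oxo-2-(triisopropylsilyloxy)buta-1,3-dien-1-yl]-4H-pyran-4-one (dienylketene, isomer with ketene and pyranone cis) | O=C=C/C(O[Si](C(C)C)(C(C)C)C(C)C)=C\c1cc(=O)c(OCc2ccc(OC)cc2)c(-c2ccc(O[Si](C(C)C)(C(C)C)C(C)C)c(CC=C(C)C)c2)o1 | intermediate (not isolated)
24 | 3-[(4-methoxyphenyl)methoxy]-2-[3-(3-methylbut-2-en-1-yl)-4-(triisopropylsilyloxy)phenyl]-7-(triisopropylsilyloxy)-4aH-chromene-4,5-dione (racemic keto tautomer of 25) | O=C1C=C(O[Si](C(C)C)(C(C)C)C(C)C)C=C2OC(-c3ccc(O[Si](C(C)C)(C(C)C)C(C)C)c(CC=C(C)C)c3)=C(OCc3ccc(OC)cc3)C(=O)C12 | intermediate (not isolated)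
25 | 5-hydroxy-3-[(4-methoxyphenyl)methoxy]-2-[3-(3-methylbut-2-en-1-yl)-4-(triisopropylsilyloxy)phenyl]-7-(triisopropylsilyloxy)-4H-chromen-4-one | CC(C)=CCc1cc(-c2oc3cc(O[Si](C(C)C)(C(C)C)C(C)C)cc(O)c3c(=O)c2OCc2ccc(OC)cc2)ccc1O[Si](C(C)C)(C(C)C)C(C)C | intermediate
26 | 3,5-dihydroxy-2-[3-(3-methylbut-2-en-1-yl)-4-(triisopropylsilyloxy)phenyl]-7-(triisopropylsilyloxy)-4H-chromen-4-one | CC(C)=CCc1cc(-c2oc3cc(O[Si](C(C)C)(C(C)C)C(C)C)cc(O)c3c(=O)c2O)ccc1O[Si](C(C)C)(C(C)C)C(C)C | intermediate
27 | isolicoflavonol, 3,5,7-trihydroxy-2-[4-hydroxy-3-(3-methylbut-2-en-1-yl)phenyl]-4H-chromen-4-one (achiral) | CC(C)=CCc1cc(-c2oc3cc(O)cc(O)c3c(=O)c2O)ccc1O | target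

Total step count: 14 (steps 1-3 ring B boronate, steps 4-6 ring C acid, steps 9-11 ynol ether, steps 7, 8, 12-14 main line).
Longest linear sequence: 8 steps (kojic acid 7 → 27 through steps 4, 5, 6, 7, 8, 12, 13, 14).

Steps most likely to fail:

1. Step 12 (benzannulation). The light may be absorbed by the 2-aryl-4-pyranone chromophore instead of the diazo group (inner-filter effect, pyranone photorearrangement), the excited diazo ketone may decay without a clean Wolff shift, or ketene 21 may dimerise before it meets the ynol ether. The fallback sets out from 13 and comes back at 22, and so at 25; it makes the same ketene in the dark. Silver-catalysed Wolff rearrangement of 13 in wet THF (PhCO2Ag, Et3N, THF/H2O, rt) would give the homologous {5-[(4-methoxyphenyl)methoxy]-6-aryl-4-oxo-4H-pyran-2-yl}acetic acid F1 (Arndt-Eistert homologation). 1-Chloro-N,N,2-trimethylprop-1-en-1-amine in CH2Cl2 would convert it under neutral conditions into the acid chloride F2. Slow addition of F2 to Et3N and 20 in CH2Cl2 would generate 21 by dehydrochlorination and trap it as cyclobutenone 22, which at 80 °C goes on to 25 as in step 12.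

2. Step 11 (ynol ether). Under the lithium amide the silyl group may be lost or may shift from oxygen to carbon, and the small, hydrolytically sensitive ynol ether may be lost on isolation. The fallback sets out from 13 and comes back at 27; it puts carbon instead of silicon on the ynol oxygen. tert-Butoxyethyne F3, a known distillable ynol ether that carries no silyl group to lose, would be used in place of 20 in the annulation of step 12. The irradiation is run at room temperature and excess F3 is evaporated below 30 °C before the 80 °C stage, because F3 itself releases ketene on heating. This would give 7-tert-butoxy-5-hydroxy-3-[(4-methoxyphenyl)methoxy]-2-[3-(3-methylbut-2-en-1-yl)-4-(triisopropylsilyloxy)phenyl]-4H-chromen-4-one F4. TFA/anisole at 0 °C would cleave the tert-butyl and PMB ethers together to give 4'-O-triisopropylsilyl isolicoflavonol F5, and TBAF/AcOH as in step 14 returns to 27.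

3. Step 8 (diazo ketone). Diazomethane may add as a 1,3-dipole to the electron-poor C2=C3 bond of the acylated pyranone or attack the carbonate carbonyl of 12, and unactivated acid would be lost as its methyl ester. The fallback sets out from 11 by way of 12 and comes back at 13; it avoids diazomethane. Anhydride 12 would be intercepted with MeNHOMe·HCl and N-methylmorpholine to give the Weinreb amide F6. MeMgBr in THF at -78 °C would give the methyl ketone F7. A detrifluoroacetylative diazo transfer would follow: LiN(SiMe3)2 and CF3CO2CH2CF3 in THF at -78 °C to the trifluoroacetyl diketone F8, then MsN3, Et3N and H2O in MeCN at rt to give 13.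

**Further compounds**
F1 | step 12 | 2-{5-[(4-methoxyphenyl)methoxy]-6-[3-(3-methylbut-2-en-1-yl)-4-(triisopropylsilyloxy)phenyl]-4-oxo-4H-pyran-2-yl}acetic acid | O=C(O)Cc1cc(=O)c(OCc2ccc(OC)cc2)c(-c2ccc(O[Si](C(C)C)(C(C)C)C(C)C)c(CC=C(C)C)c2)o1
F2 | step 12 | 2-{5-[(4-methoxyphenyl)methoxy]-6-[3-(3-methylbut-2-en-1-yl)-4-(triisopropylsilyloxy)phenyl]-4-oxo-4H-pyran-2-yl}acetyl chloride | O=C(Cl)Cc1cc(=O)c(OCc2ccc(OC)cc2)c(-c2ccc(O[Si](C(C)C)(C(C)C)C(C)C)c(CC=C(C)C)c2)o1
F3 | step 11 | tert-butoxyethyne | C#COC(C)(C)C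
F4 | step 11 | 7-tert-butoxy-5-hydroxy-3-[(4-methoxyphenyl)methoxy]-2-[3-(3-methylbut-2-en-1-yl)-4-(triisopropylsilyloxy)phenyl]-4H-chromen-4-one | CC(C)=CCc1cc(-c2oc3cc(OC(C)(C)C)cc(O)c3c(=O)c2OCc2ccc(OC)cc2)ccc1O[Si](C(C)C)(C(C)C)C(C)C
F5 | step 11 | 3,5,7-trihydroxy-2-[3-(3-methylbut-2-en-1-yl)-4-(triisopropylsilyloxy)phenyl]-4H-chromen-4-one | CC(C)=CCc1cc(-c2oc3cc(O)cc(O)c3c(=O)c2O)ccc1O[Si](C(C)C)(C(C)C)C(C)C
F6 | step 8 | N-methoxy-5-[(4-methoxyphenyl)methoxy]-N-methyl-6-[3-(3-methylbut-2-en-1-yl)-4-(triisopropylsilyloxy)phenyl]-4-oxo-4H-pyran-2-carboxamide | CON(C)C(=O)c1cc(=O)c(OCc2ccc(OC)cc2)c(-c2ccc(O[Si](C(C)C)(C(C)C)C(C)C)c(CC=C(C)C)c2)o1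
F7 | step 8 | 2-acetyl-5-[(4-methoxyphenyl)methoxy]-6-[3-(3-methylbut-2-en-1-yl)-4-(triisopropylsilyloxy)phenyl]-4H-pyran-4-one | CC(=O)c1cc(=O)c(OCc2ccc(OC)cc2)c(-c2ccc(O[Si](C(C)C)(C(C)C)C(C)C)c(CC=C(C)C)c2)o1
F8 | step 8 | 4,4,4-trifluoro-1-{5-[(4-methoxyphenyl)methoxy]-6-[3-(3-methylbut-2-en-1-yl)-4-(triisopropylsilyloxy)phenyl]-4-oxo-4H-pyran-2-yl}butane-1,3-dione | O=C(CC(=O)C(F)(F)F)c1cc(=O)c(OCc2ccc(OC)cc2)c(-c2ccc(O[Si](C(C)C)(C(C)C)C(C)C)c(CC=C(C)C)c2)o1
A1 | direct plan | methyl 4-hydroxybenzoate | COC(=O)c1ccc(O)cc1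
A2 | direct plan | methyl 4-hydroxy-3-(3-methylbut-2-en-1-yl)benzoate | COC(=O)c1ccc(O)c(CC=C(C)C)c1
A3 | direct plan | methyl 4-(benzyloxy)-3-(3-methylbut-2-en-1-yl)benzoate | COC(=O)c1ccc(OCc2ccccc2)c(CC=C(C)C)c1
A4 | direct plan | ethyl 2-(benzyloxy)-3-[4-(benzyloxy)-3-(3-methylbut-2-en-1-yl)phenyl]-3-oxopropanoate (racemic) | CCOC(=O)C(OCc1ccccc1)C(=O)c1ccc(OCc2ccccc2)c(CC=C(C)C)c1
A5 | direct plan | phloroglucinol (benzene-1,3,5-triol) | Oc1cc(O)cc(O)c1
A6 | direct plan | 3-(benzyloxy)-2-[4-(benzyloxy)-3-(3-methylbut-2-en-1-yl)phenyl]-5,7-dihydroxy-4H-chromen-4-one | CC(C)=CCc1cc(-c2oc3cc(O)cc(O)c3c(=O)c2OCc2ccccc2)ccc1OCc1ccccc1
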